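Whether we read the flask at 5.0 s or at 2.0 min, the decision for the next run is the same: do we charge it as it stands, or must the protic impurity come down first?

| flask | starting material | protic impurity | remark | time |
|---|---|---|---|---|
| cedar | 0.13 mM | 0.040 mM | run made earlier |  |
| ash | 0.30 mM | 0.040 mM | run made earlier |  |
| larch | 0.20 mM | 0.080 mM | run made earlier |  |
| flask | 0.20 mM | 0.0400 mM |  | 2.0 min |

| run | time / s | target / % | isomer of the product / % | starting material / % |
|---|---|---|---|---|
| cedar | 10.0 | 6.2 | 3.2 | 52.1 |
| cedar | 20.0 | 17.4 | 9.8 | 28.0 |
| cedar | 30.0 | 26.8 | 15.6 | 16.1 |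
| cedar | 60.0 | 42.7 | 25.3 | 3.1 |
| cedar | 120 | 46.9 | 30.6 | 0.3 |
| ash | 10.0 | 5.9 | 4.0 | 54.0 |
| ash | 30.0 | 29.0 | 15.2 | 18.6 |
| ash | 60.0 | 48.0 | 24.8 | 4.8 |
| ash | 80.0 | 53.7 | 28.2 | 1.4 |
| ash | 120 | 55.6 | 30.2 | 0 |
| larch | 10.0 | 6.1 | 3.0 | 46.3 |
| larch | 30.0 | 25.6 | 13.7 | 13.7 |
| larch | 60.0 | 39.6 | 22.0 | 1.7 |
| larch | 80.0 | 41.1 | 24.2 | 0.6 |
| larch | 120 | 43.1 | 25.1 | 0 |

(scatter of a reading: 0.5 percentage points)

- share of target in target plus isomer of the product at 5.0 s
- share of target in target plus isomer of the product at 2.0 min
- which of target and isomer of the product there is more of at 2.0 min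

- the earlier runs were read with a standard deviation of 0.5 percentage points
- a reading or a percentage of target counts all its forms, free or not

We follow one molecule to the fork where it becomes either target or isomer of the product, and we count the outcomes at 30.0 s, summed over the cedar, ash and larch runs, since the earliest readings carry more scatter:

f = 81.4% / (81.4% + 44.5%) = 64.7%

This f is the fork share, or selectivity: the chance that a molecule leaving the fork becomes target and not isomer.

Larch, with doubled impurity, reads 65.1% at that time, between cedar at 63.2% and ash at 65.6%. So these readings give us no ground to lower the impurity for the sake of the share. The yield is a separate question: at 120 s, target plus isomer of the product reads 68.2% in larch against 85.8% in ash, but those two runs differ in starting material as well as in impurity.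

At 120 s the share reads 60.5% in cedar and 64.8% in ash. The flask's charge lies between theirs, so we commit to f at 5.0 s, to a share between those two at 2.0 min, and to target leading.

The forecast said 65%, 63% and target, reading the late drift thus: “This suggests a small loss of target to isomer, or a slightly lower late selectivity”.

The simulation gives 65.6% at 5.0 s and 63.9% at 2.0 min, with 52.0% target against 29.3% isomer, and with 16.1% of the starting material charged standing as quenched substrate at 2.00 min.

    starting material → intermediate (k = 0.0500 s⁻¹)
    intermediate ⇌ target (K = 1.00, k = 0.0430 s⁻¹)
    intermediate ⇌ isomer of the product (K = 21.0, k = 0.0210 s⁻¹)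
    crystals ⇌ target, rate k4*(cs4 - [target]) while solid is left; crystals form when [target] > cs4 (solubility = 0.00460 mM, k = 1.30 s⁻¹)
    starting material + protic impurity → quenched substrate (k = 490 M⁻¹ s⁻¹)

In the flask at 2.00 min, crystals hold 49.7% of the charge, counted within the 52.0% of target. With the loss of target from solution into crystals taken away, both ways, the simulated run of this flask falls in share at 2.0 min from 63.9% to 24.3% and the lead turns, so that loss is one reason, though not shown to be the main one, why target leads in the flask.

With 0.050 mM of starting material, f gives 64.7% at 5.0 s, and the simulation gives 65.6%. At 2.00 min that neighbour flask stands at 48.2%, with 33.0% target against 35.4% isomer.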